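The pyranone ring (ring C) is cut at C2–C3 and at O1–C8a, so that C2 and O1 arrive together as formaldehyde. The precursor is an open allyl β-keto ester: the future C3, acidified by the C4 ketone, ring B and the ester, faces a ring A that carries fluorine at the future C8a, ortho to the C4 carbonyl. In one operation the C3 enolate is hydroxymethylated and the new alkoxide displaces the C8a fluoride (SNAr), closing ring C with the prenyl group unambiguously at C6. The ester, which blocks dehydration, then leaves in an enantioselective decarboxylative protonation that sets (3S).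

Key step: step 11

Assumptions (remarks on the chemistry):
- Compounds 1 and 9 are taken to be commercially available; "prenyl" means 3-methylbut-2-en-1-yl and "MOM" means methoxymethyl.
- The first lithiation of 10 is taken to occur between the two MOM ethers (two chelating directing groups) rather than next to fluorine.
- The enantiomer of the phosphinooxazoline ligand in step 12 is taken to be the one that delivers the (3S) ketone.
- Compounds 17, 18 and 19 are racemic; the only stereocenter of the target, C3, is (S) and is set in step 12.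

**Ring B fragment**

Step 1
Reactants: 1 3-bromo-4,5-dihydroxybenzaldehyde
Product: 2 3-bromo-5-hydroxy-4-methoxybenzaldehyde
Conditions: MeI (1.1 equiv), Li2CO3 (1.1 equiv), DMF, 40 °C
Reagents that add atoms: iodomethane, CI
Why: Williamson etherification of the more acidic 4-hydroxyl (para to the formyl group, ortho to bromine), the only phenol deprotonated by one equivalent of the weak base.

Step 2
Reactants: 2 3-bromo-5-hydroxy-4-methoxybenzaldehyde
Product: 3 3-bromo-4-methoxy-5-(methoxymethoxy)benzaldehyde
Conditions: MOMCl, i-Pr2NEt, CH2Cl2, 0 °C to rt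
Reagents that add atoms: chloromethyl methyl ether, COCCl
Why: O-alkylation of the remaining phenol gives a base-stable acetal that should survive the organometallic and strongly basic steps ahead.

Step 3
Reactants: 3 3-bromo-4-methoxy-5-(methoxymethoxy)benzaldehyde
Product: 4 4-methoxy-3-(methoxymethoxy)-5-prenylbenzaldehyde
Conditions: tributyl(prenyl)stannane, Pd(PPh3)4 (5 mol%), DMF, 100 °C
Reagents that add atoms: tributyl(3-methylbut-2-en-1-yl)stannane, CCCC[Sn](CCCC)(CCCC)CC=C(C)C
Why: Stille coupling of the aryl bromide with the allylic stannane should transfer the prenyl group in its linear form and tolerates the aldehyde and the MOM ether.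

Step 4
Reactants: 4 4-methoxy-3-(methoxymethoxy)-5-prenylbenzaldehyde
Product: 6 2-[4-methoxy-3-(methoxymethoxy)-5-prenylphenyl]acetonitrile, via N-(1-tosylvinyl)formamide 5 (not isolated)
Conditions: TosMIC, t-BuOK, DME, −40 °C to rt; then MeOH, 65 °C
Reagents that add atoms: p-toluenesulfonylmethyl isocyanide, Cc1ccc(cc1)S(=O)(=O)C[N+]#[C-]
Why: van Leusen reductive cyanation, in which the TosMIC anion adds to the aldehyde, the oxazoline adduct opens to formamide 5, and methanolysis with loss of methyl formate and sulfinate gives the one-carbon-homologated nitrile.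

Step 5
Reactants: 6 2-[4-methoxy-3-(methoxymethoxy)-5-prenylphenyl]acetonitrile
Product: 7 2-[4-methoxy-3-(methoxymethoxy)-5-prenylphenyl]acetic acid
Conditions: KOH, EtOH–H2O, 85 °C; then 1 M HCl to pH 3, 0 °C
Reagents that add atoms: potassium hydroxide, [K+].[OH-]; water, O
Why: Alkaline nitrile hydrolysis, to which the MOM ether, the aryl methyl ether and the prenyl group are inert, followed by a brief cold acidification that should leave the acetal intact.

Step 6
Reactants: 7 2-[4-methoxy-3-(methoxymethoxy)-5-prenylphenyl]acetic acid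
Product: 8 allyl 2-[4-methoxy-3-(methoxymethoxy)-5-prenylphenyl]acetate
Conditions: allyl bromide, K2CO3, DMF, rt
Reagents that add atoms: allyl bromide, C=CCBr
Why: SN2 alkylation of the carboxylate installs the allyl ester that later allows palladium-mediated decarboxylation.

**Ring A fragment**

Step 7
Reactants: 9 5-fluorobenzene-1,3-diol
Product: 10 1-fluoro-3,5-bis(methoxymethoxy)benzene
Conditions: MOMCl (2.4 equiv), i-Pr2NEt, CH2Cl2, 0 °C to rt
Reagents that add atoms: chloromethyl methyl ether, COCCl
Why: Double O-alkylation gives two strong ortho-directing acetal groups and keeps both oxygens non-phenoxide, hence non-deactivating, for the later SNAr.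

Step 8
Reactants: 10 1-fluoro-3,5-bis(methoxymethoxy)benzene
Product: 12 5-fluoro-1,3-bis(methoxymethoxy)-2-prenylbenzene, via aryllithium 11 (not isolated)
Conditions: n-BuLi, THF, 0 °C; then CuI (10 mol%), prenyl bromide, −78 °C to rt
Reagents that add atoms: 1-bromo-3-methylbut-2-ene, CC(C)=CCBr
Why: Directed ortho-metalation at the position flanked by both MOM ethers (the aryllithium has fluorine para and is stable at 0 °C), followed by copper-catalysed SN2 allylation with prenyl bromide.

Step 9
Reactants: 12 5-fluoro-1,3-bis(methoxymethoxy)-2-prenylbenzene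
Product: 14 6-fluoro-2,4-bis(methoxymethoxy)-3-prenylbenzoic acid, via aryllithium 13 (not isolated)
Conditions: s-BuLi, THF, −78 °C; CO2; then 1 M HCl to pH 3, 0 °C
Reagents that add atoms: carbon dioxide, O=C=O
Why: Second directed ortho-metalation at one of the two equivalent ring positions flanked by fluorine and a MOM ether, held at −78 °C so that LiF is not lost to an aryne, then carboxylation.

**Union and endgame**

Step 10
Reactants: 14 6-fluoro-2,4-bis(methoxymethoxy)-3-prenylbenzoic acid; 8 allyl 2-[4-methoxy-3-(methoxymethoxy)-5-prenylphenyl]acetate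
Product: 17 allyl 3-[6-fluoro-2,4-bis(methoxymethoxy)-3-prenylphenyl]-2-[4-methoxy-3-(methoxymethoxy)-5-prenylphenyl]-3-oxopropanoate (racemic), via acyl imidazolide 15 (not isolated), via lithium enolate 16 (not isolated)
Conditions: 14, 1,1'-carbonyldiimidazole, THF, rt; 8, LiN(SiMe3)2 (2.2 equiv), THF, −78 °C; combine, −78 to 0 °C; aq. NH4Cl
Reagents that add atoms: none
Why: Crossed Claisen condensation in which ester enolate 16 is C-acylated by acyl imidazolide 15 under neutral activation that spares the MOM ethers, the second equivalent of base removing the acidic C–H of the product to drive the reaction.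

Step 11
Reactants: 17 allyl 3-[6-fluoro-2,4-bis(methoxymethoxy)-3-prenylphenyl]-2-[4-methoxy-3-(methoxymethoxy)-5-prenylphenyl]-3-oxopropanoate
Product: 19 allyl 5,7-bis(methoxymethoxy)-3-[4-methoxy-3-(methoxymethoxy)-5-prenylphenyl]-4-oxo-6-prenylchromane-3-carboxylate (racemic), via carbinol 18 (not isolated)
Conditions: (CH2O)n (5 equiv), Cs2CO3 (1.5 equiv), anhydrous DMF, rt then 50 °C
Reagents that add atoms: formaldehyde (from paraformaldehyde), C=O
Why: Cs2CO3 deprotonates the doubly activated C3–H of 17 and the enolate adds to formaldehyde (aldol hydroxymethylation, C2–C3 bond) to give the quaternary carbinol 18, whose alkoxide attacks C8a of ring A and expels fluoride through a Meisenheimer complex stabilised by the ortho C4 carbonyl (SNAr, O1–C8a bond). The closest known reaction types are tandem aldol/SNAr annulations of 2-fluoroaryl ketones and the base-mediated closure of 1-(2-fluoroaryl)-3-hydroxypropan-1-ones to chroman-4-ones. Ring C closes in a six-membered exo mode, the alkoxide adding to the aromatic carbon C8a with fluoride as the exocyclic leaving group (addition–elimination). C3 becomes a quaternary center and is formed racemic on purpose, since it is re-made as C3–H under catalyst control in step 12. The step needs O-arylation by the alkoxide and not by the ester-enolate oxygen (which would give a 2-allyloxyisoflavone), and closure onto C8a and not C5; the first is secured by excess formaldehyde holding the reversible aldol on the carbinol side, by the far higher nucleophilicity of the alkoxide and by the quaternary C3 (no dehydration, no second hydroxymethylation), the second by fluorine standing only at C8a. Both MOM-oxy groups are meta to the leaving group, so they do not donate into the ipso carbon, and the phenols stay masked so that no deactivating phenoxide forms.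

Step 12
Reactants: 19 allyl 5,7-bis(methoxymethoxy)-3-[4-methoxy-3-(methoxymethoxy)-5-prenylphenyl]-4-oxo-6-prenylchromane-3-carboxylate
Product: 20 (3S)-5,7-bis(methoxymethoxy)-3-[4-methoxy-3-(methoxymethoxy)-5-prenylphenyl]-6-prenylchroman-4-one
Conditions: Pd(OAc)2 (10 mol%), (CF3)3-t-BuPHOX (12.5 mol%, its enantiomer chosen for the (3S) product), Meldrum's acid (2.5 equiv), 1,4-dioxane, 40 °C
Reagents that add atoms: none
Why: Palladium-catalysed decarboxylative asymmetric protonation, in which the zerovalent palladium–phosphinooxazoline complex ionises the allyl ester, CO2 is lost, and the ligand-bound enolate is protonated at C3 on one face by Meldrum's acid (catalyst control) under neutral conditions that should not epimerise the new (3S) center, Meldrum's acid also taking up the allyl group.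

Step 13
Reactants: 20 (3S)-5,7-bis(methoxymethoxy)-3-[4-methoxy-3-(methoxymethoxy)-5-prenylphenyl]-6-prenylchroman-4-one
Product: 21 (3S)-5,7-dihydroxy-3-(3-hydroxy-4-methoxy-5-prenylphenyl)-6-prenylchroman-4-one
Conditions: ZnBr2 (3 equiv), n-PrSH (6 equiv), CH2Cl2, 0 °C, short reaction time; pH 7 buffer work-up
Reagents that add atoms: none
Why: Lewis acid–thiol acetal cleavage, in which ZnBr2 activates each aryl MOM ether and the thiol traps the methoxymethyl cation, is fast and base-free at 0 °C and is chosen so that the enolisable C3 stereocenter and the prenyl groups next to the freed phenols are left untouched.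

**Compound list**

1 | 3-bromo-4,5-dihydroxybenzaldehyde | O=Cc1cc(O)c(O)c(Br)c1 | starting material
2 | 3-bromo-5-hydroxy-4-methoxybenzaldehyde | O=Cc1cc(O)c(OC)c(Br)c1 | intermediate
3 | 3-bromo-4-methoxy-5-(methoxymethoxy)benzaldehyde | O=Cc1cc(OCOC)c(OC)c(Br)c1 | intermediate
4 | 4-methoxy-3-(methoxymethoxy)-5-prenylbenzaldehyde | O=Cc1cc(OCOC)c(OC)c(CC=C(C)C)c1 | intermediate
5 | N-{2-[4-methoxy-3-(methoxymethoxy)-5-prenylphenyl]-1-tosylethenyl}formamide (not isolated, alkene geometry undefined) | O=CNC(=Cc1cc(OCOC)c(OC)c(CC=C(C)C)c1)S(=O)(=O)c1ccc(C)cc1 | intermediate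
6 | 2-[4-methoxy-3-(methoxymethoxy)-5-prenylphenyl]acetonitrile | N#CCc1cc(OCOC)c(OC)c(CC=C(C)C)c1 | intermediate
7 | 2-[4-methoxy-3-(methoxymethoxy)-5-prenylphenyl]acetic acid | OC(=O)Cc1cc(OCOC)c(OC)c(CC=C(C)C)c1 | intermediate
8 | allyl 2-[4-methoxy-3-(methoxymethoxy)-5-prenylphenyl]acetate | C=CCOC(=O)Cc1cc(OCOC)c(OC)c(CC=C(C)C)c1 | intermediate
9 | 5-fluorobenzene-1,3-diol | Oc1cc(O)cc(F)c1 | starting material
10 | 1-fluoro-3,5-bis(methoxymethoxy)benzene | COCOc1cc(F)cc(OCOC)c1 | intermediate
11 | [4-fluoro-2,6-bis(methoxymethoxy)phenyl]lithium (not isolated) | [Li]c1c(OCOC)cc(F)cc1OCOC | intermediate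
12 | 5-fluoro-1,3-bis(methoxymethoxy)-2-prenylbenzene | COCOc1cc(F)cc(OCOC)c1CC=C(C)C | intermediate
13 | [6-fluoro-2,4-bis(methoxymethoxy)-3-prenylphenyl]lithium (not isolated) | [Li]c1c(F)cc(OCOC)c(CC=C(C)C)c1OCOC | intermediate
14 | 6-fluoro-2,4-bis(methoxymethoxy)-3-prenylbenzoic acid | OC(=O)c1c(F)cc(OCOC)c(CC=C(C)C)c1OCOC | intermediate
15 | [6-fluoro-2,4-bis(methoxymethoxy)-3-prenylphenyl](imidazol-1-yl)methanone (not isolated) | O=C(c1c(F)cc(OCOC)c(CC=C(C)C)c1OCOC)n1ccnc1 | intermediate
16 | lithium enolate of 8 (not isolated, geometry undefined) | C=CCOC(O[Li])=Cc1cc(OCOC)c(OC)c(CC=C(C)C)c1 | intermediate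
17 | allyl 3-[6-fluoro-2,4-bis(methoxymethoxy)-3-prenylphenyl]-2-[4-methoxy-3-(methoxymethoxy)-5-prenylphenyl]-3-oxopropanoate (racemic) | C=CCOC(=O)C(c1cc(OCOC)c(OC)c(CC=C(C)C)c1)C(=O)c1c(F)cc(OCOC)c(CC=C(C)C)c1OCOC | intermediate
18 | allyl 3-[6-fluoro-2,4-bis(methoxymethoxy)-3-prenylphenyl]-2-(hydroxymethyl)-2-[4-methoxy-3-(methoxymethoxy)-5-prenylphenyl]-3-oxopropanoate (racemic, not isolated) | C=CCOC(=O)C(CO)(c1cc(OCOC)c(OC)c(CC=C(C)C)c1)C(=O)c1c(F)cc(OCOC)c(CC=C(C)C)c1OCOC | intermediate
19 | allyl 5,7-bis(methoxymethoxy)-3-[4-methoxy-3-(methoxymethoxy)-5-prenylphenyl]-4-oxo-6-prenylchromane-3-carboxylate (racemic) | C=CCOC(=O)C1(c2cc(OCOC)c(OC)c(CC=C(C)C)c2)COc2cc(OCOC)c(CC=C(C)C)c(OCOC)c2C1=O | intermediate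
20 | (3S)-5,7-bis(methoxymethoxy)-3-[4-methoxy-3-(methoxymethoxy)-5-prenylphenyl]-6-prenylchroman-4-one | COc1c(OCOC)cc([C@H]2COc3cc(OCOC)c(CC=C(C)C)c(OCOC)c3C2=O)cc1CC=C(C)C | intermediate
21 | (3S)-5,7-dihydroxy-3-(3-hydroxy-4-methoxy-5-prenylphenyl)-6-prenylchroman-4-one | COc1c(O)cc([C@H]2COc3cc(O)c(CC=C(C)C)c(O)c3C2=O)cc1CC=C(C)C | target

**Count and risks**

Total step count: 13. Longest linear sequence: 10 steps (steps 1–6, then 10–13); the ring A branch (steps 7–9) joins at step 10.

Steps most likely to fail:

1. Step 11 (key step). Retro-aldol loss of formaldehyde may outrun a slow SNAr on the alkoxy-substituted ring, letting the ester-enolate oxygen arylate instead, or alkoxide may open the product by retro-Claisen cleavage. Fallback, from 17 back to 19: hydroxymethylation under near-neutral conditions (37% aqueous formaldehyde, KHCO3, THF, rt) should allow the carbinol 18 to be isolated. Silylation (Me3SiCl, imidazole, CH2Cl2) would give the trimethylsilyl ether F1. Catalytic anhydrous fluoride (tetrabutylammonium difluorotriphenylsilicate or CsF, DMF, rt to 50 °C) would then trigger a silyl-transfer SNAr, in which the displaced fluoride carries the chain and Me3SiF is lost, to give 19 with no stoichiometric base and no free enolate.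

2. Step 12. Facial discrimination in the protonation may be poor because ring B has no ortho substituent to hold it perpendicular to the enolate plane, and the product may partly racemise by enolisation. Fallback, from 20 of insufficient enantiomeric purity back to 20: asymmetric transfer hydrogenation with dynamic kinetic resolution (RuCl[(S,S)-TsDPEN](p-cymene), HCO2H/Et3N, DMF, 40 °C). The amine equilibrates C3 and the catalyst should reduce the (3S) ketone faster, anti to the aryl group, to give the cis-(3S,4S)-isoflavan-4-ol F2. Dess–Martin periodinane (CH2Cl2, 0 °C) would then return the (3S) ketone 20 without touching C3.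

3. Step 13. Lewis-acid-promoted enolisation at C3 may erode the configuration, or cleavage of the three acetals may be incomplete within the short time that the stereocenter tolerates. Fallback, from 19 to 21: the MOM groups are removed before the stereocenter exists (ZnBr2, n-PrSH, CH2Cl2, rt) to give the racemic triphenol F3. Silylation (t-BuMe2SiOTf, 2,6-lutidine, CH2Cl2) would give the tris(tert-butyldimethylsilyl) ether F4. Decarboxylative protonation under the conditions of step 12 would give the (3S)-tris-silyl isoflavanone F5, and buffered desilylation (HF·pyridine, pyridine, THF, 0 °C) would give 21.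

Further compounds

F1 | step 11 | allyl 3-[6-fluoro-2,4-bis(methoxymethoxy)-3-prenylphenyl]-2-[4-methoxy-3-(methoxymethoxy)-5-prenylphenyl]-3-oxo-2-[(trimethylsilyloxy)methyl]propanoate (racemic) | C=CCOC(=O)C(CO[Si](C)(C)C)(c1cc(OCOC)c(OC)c(CC=C(C)C)c1)C(=O)c1c(F)cc(OCOC)c(CC=C(C)C)c1OCOC
F2 | step 12 | (3S,4S)-5,7-bis(methoxymethoxy)-3-[4-methoxy-3-(methoxymethoxy)-5-prenylphenyl]-6-prenylchroman-4-ol | COc1c(OCOC)cc([C@H]2COc3cc(OCOC)c(CC=C(C)C)c(OCOC)c3[C@H]2O)cc1CC=C(C)C
F3 | step 13 | allyl 5,7-dihydroxy-3-(3-hydroxy-4-methoxy-5-prenylphenyl)-4-oxo-6-prenylchromane-3-carboxylate (racemic) | C=CCOC(=O)C1(c2cc(O)c(OC)c(CC=C(C)C)c2)COc2cc(O)c(CC=C(C)C)c(O)c2C1=O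
F4 | step 13 | allyl 5,7-bis(tert-butyldimethylsilyloxy)-3-[3-(tert-butyldimethylsilyloxy)-4-methoxy-5-prenylphenyl]-4-oxo-6-prenylchromane-3-carboxylate (racemic) | C=CCOC(=O)C1(c2cc(O[Si](C)(C)C(C)(C)C)c(OC)c(CC=C(C)C)c2)COc2cc(O[Si](C)(C)C(C)(C)C)c(CC=C(C)C)c(O[Si](C)(C)C(C)(C)C)c2C1=O
F5 | step 13 | (3S)-5,7-bis(tert-butyldimethylsilyloxy)-3-[3-(tert-butyldimethylsilyloxy)-4-methoxy-5-prenylphenyl]-6-prenylchroman-4-one | COc1c(O[Si](C)(C)C(C)(C)C)cc([C@H]2COc3cc(O[Si](C)(C)C(C)(C)C)c(CC=C(C)C)c(O[Si](C)(C)C(C)(C)C)c3C2=O)cc1CC=C(C)C
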